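**Retrosynthetic overview**

1. Feature: the cyclopentane C8–C12 carries cis (α) oxygens at C9 and C11, trans chains at C8 and C12 and the (13E)-allylic C15 carbinol. This is the pattern that the folded all-Z C5–C15 skipped tetraene of a C20 acid acquires from two O2; the C19 (R) carbinol lies outside this array and is brought in ready-made.
2. Target ⇐ O–O reduction of the 9α,11α-endoperoxide (2,3-dioxabicyclo[2.2.1]heptane) of 19(R)-hydroxy-prostaglandin H2.
3. Endoperoxide ⇐ 19(R)-hydroxyarachidonic acid + 2 O2 on prostaglandin endoperoxide H synthase (bonds O–C11, O–C9, C8–C12, O–C15); the 1,2-dioxolane closes first, the cyclopentane second.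
4. Tetraene acid ⇐ C20 skipped tetrayne ester by four-fold cis semi-hydrogenation ⇐ three copper-mediated sp–sp3 couplings at C6–C7, C10–C11 and C13–C14.
5. Blocks: methyl hex-5-ynoate (C1–C6), 4-chlorobut-2-yn-1-ol (C7–C10), prop-2-yn-1-ol (C11–C13), and (R)-hept-6-yn-2-ol (C14–C20) from (R)-propylene oxide.

Key step: step 10

Assumption: the C19 hydroxyl is carried unprotected from step 7 onward, and step 10 is planned on a milligram scale because the synthase is expected to inactivate itself after a limited number of turnovers.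

**Step 1**
Reactants: 1 (4-bromobut-1-yn-1-yl)trimethylsilane; 2 (R)-propylene oxide
Product: 4 (R)-7-(trimethylsilyl)hept-6-yn-2-ol, via [4-(trimethylsilyl)but-3-yn-1-yl]magnesium bromide 3 (not isolated)
Conditions: Mg, THF, 40 °C; then CuI (10 mol %), 2, −30 → 0 °C; aq NH4Cl
Reagents that add atoms: none
Why: Copper-catalysed Grignard opening of a terminal epoxide proceeds by SN2 attack at the unsubstituted CH2, so the C–O stereocentre of 2 is carried unchanged into the (R)-carbinol that becomes C19.

**Step 2**
Reactants: 4 (R)-7-(trimethylsilyl)hept-6-yn-2-ol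
Product: 5 (R)-hept-6-yn-2-ol
Conditions: K2CO3 (0.2 equiv), MeOH, rt
Reagents that add atoms: none
Why: Base-catalysed methanolysis of the alkynyl C–Si bond (protodesilylation) should free the terminal alkyne without touching the remote carbinol centre.

**Step 3**
Reactants: 6 methyl hex-5-ynoate; 7 4-chlorobut-2-yn-1-ol
Product: 10 methyl 10-hydroxydeca-5,8-diynoate, via 4-iodobut-2-yn-1-ol 8 (not isolated), via copper acetylide of methyl hex-5-ynoate 9 (not isolated)
Conditions: CuI (1 equiv), NaI (1 equiv), Cs2CO3 (1 equiv), DMF, rt, Ar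
Reagents that add atoms: none
Why: Finkelstein exchange gives the propargylic iodide, which the copper acetylide attacks at the sp3 carbon (copper-mediated alkyne–propargyl halide coupling), the carbonate base being too mild to alkylate the free hydroxyl, touch the ester or isomerise the skipped diyne to an allene.

**Step 4**
Reactants: 10 methyl 10-hydroxydeca-5,8-diynoate
Product: 11 methyl 10-bromodeca-5,8-diynoate
Conditions: CBr4, PPh3, CH2Cl2, −20 → 0 °C
Reagents that add atoms: carbon tetrabromide, BrC(Br)(Br)Br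
Why: The Appel reaction should convert the primary propargylic alcohol into the bromide under neutral conditions that spare the ester and the skipped diyne.

**Step 5**
Reactants: 11 methyl 10-bromodeca-5,8-diynoate; 12 prop-2-yn-1-ol
Product: 14 methyl 13-hydroxytrideca-5,8,11-triynoate, via copper acetylide of prop-2-yn-1-ol 13 (not isolated)
Conditions: CuI (1 equiv), Cs2CO3 (1 equiv), DMF, 0 °C → rt, Ar
Reagents that add atoms: none
Why: The same copper-mediated alkyne–propargyl halide coupling applies, the bromide being reactive enough without halide exchange and the free hydroxyl of 12 being tolerated.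

**Step 6**
Reactants: 14 methyl 13-hydroxytrideca-5,8,11-triynoate
Product: 15 methyl 13-bromotrideca-5,8,11-triynoate
Conditions: CBr4, PPh3, CH2Cl2, −30 → 0 °C; short silica plug, used at once
Reagents that add atoms: carbon tetrabromide, BrC(Br)(Br)Br
Why: The Appel reaction works as in step 4, and the cold, neutral conditions with immediate use are chosen because the skipped triyne bromide is sensitive to air and base.

**Step 7**
Reactants: 15 methyl 13-bromotrideca-5,8,11-triynoate; 5 (R)-hept-6-yn-2-ol
Product: 17 methyl (19R)-19-hydroxyicosa-5,8,11,14-tetraynoate, via copper acetylide of (R)-hept-6-yn-2-ol 16 (not isolated)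
Conditions: CuI (1 equiv), Cs2CO3 (1 equiv), DMF, 0 °C → rt, Ar
Reagents that add atoms: none
Why: Copper-mediated alkyne–propargyl halide coupling closes the C13–C14 bond, the secondary hydroxyl not being deprotonated by carbonate and the C19 centre lying far from the reacting carbons.

**Step 8**
Reactants: 17 methyl (19R)-19-hydroxyicosa-5,8,11,14-tetraynoate
Product: 18 methyl (5Z,8Z,11Z,14Z,19R)-19-hydroxyicosa-5,8,11,14-tetraenoate
Conditions: H2 (1 atm), P-2 nickel boride (Ni2B, from Ni(OAc)2·4H2O and NaBH4), ethylenediamine, EtOH, rt, stopped at 4 equiv H2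
Reagents that add atoms: none
Why: Catalytic semi-hydrogenation delivers H2 syn on the poisoned nickel surface, so each alkyne should give the Z alkene and the amine-modified catalyst should stop at the alkene stage; C19 is untouched.

**Step 9**
Reactants: 18 methyl (5Z,8Z,11Z,14Z,19R)-19-hydroxyicosa-5,8,11,14-tetraenoate
Product: 19 (5Z,8Z,11Z,14Z,19R)-19-hydroxyicosa-5,8,11,14-tetraenoic acid [19(R)-hydroxyarachidonic acid]
Conditions: LiOH·H2O, THF/H2O 2:1, rt, Ar; then 1 M HCl to pH 4, 0 °C
Reagents that add atoms: lithium hydroxide (hydroxide oxygen), [Li+].[OH-]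
Why: Saponification by acyl substitution should free the carboxylate needed for enzyme binding, the skipped Z-tetraene being stable to hydroxide at room temperature when air is excluded.

**Step 10**
Reactants: 19 19(R)-hydroxyarachidonic acid
Product: 21 19(R)-hydroxy-prostaglandin H2 [(5Z,13E,15S,19R)-9α,11α-epidioxy-15,19-dihydroxyprosta-5,13-dien-1-oic acid], via 19(R)-hydroxy-PGG2 hydroperoxide 20 (not isolated)
Conditions: O2, ovine prostaglandin endoperoxide H synthase 1 (holoenzyme with hematin, C34H33FeN4O5), hydroquinone (1 mM), 0.1 M Tris-HCl pH 8.0, 19 at 0.1 mM, 25 °C, 2 min; citric acid to pH 3.5, cold Et2O extraction, 0 °C, used at once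
Reagents that add atoms: dioxygen, O=O
Why: The tyrosyl radical of the cyclooxygenase site should abstract the pro-S hydrogen at C13, O2 adds at C11 of the C11–C15 pentadienyl radical, the 11-peroxyl radical closes onto C9 (O–C9 bond), the C8 radical closes onto C12 (C8–C12 bond) to complete the 2,3-dioxabicyclo[2.2.1]heptane, and the C13–C15 allyl radical takes the second O2 at C15 to give hydroperoxide 20, which the peroxidase site reduces to carbinol 21 at the expense of hydroquinone. The closest known reaction type is this same bis-dioxygenation of arachidonic acid and of its ω-hydroxylated congener, the 20-hydroxy acid, to prostaglandin endoperoxides. The 1,2-dioxolane closes first and the cyclopentane second, both by 5-exo-trig radical cyclisation. The five new stereocentres are set by the protein: O2 enters C11 on the face opposite the abstracted hydrogen (11α), the fold of the chain in the channel puts the C9 oxygen cis to it (9α) and forces the C8 and C12 chains trans, and the second O2 is delivered to one face of C15 (15S), while C19 (R) comes in with 19. The step needs abstraction at C13 only and complete double dioxygenation instead of release of 11- or 15-mono-oxygenated acids; the carboxylate anchor and the hydrophobic ω-groove of the channel should secure this, since the C19 hydroxyl sits four carbons beyond C15 at the flexible end of that groove.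

**Step 11**
Reactants: 21 19(R)-hydroxy-prostaglandin H2
Product: 22 19(R)-hydroxy-prostaglandin F2α [(5Z,9α,11α,13E,15S,19R)-9,11,15,19-tetrahydroxyprosta-5,13-dien-1-oic acid]
Conditions: SnCl2·2H2O (excess), EtOH/Et2O, 0.1 M HCl, 0 °C → rt; reversed-phase HPLC
Reagents that add atoms: none
Why: Divalent tin reduces the dialkyl peroxide O–O bond by two electrons without touching either C–O bond, so the cis-9α,11α-diol follows directly from the bicyclic endoperoxide and no stereocentre is made or disturbed.

**Compound list**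

1 | (4-bromobut-1-yn-1-yl)trimethylsilane | C[Si](C)(C)C#CCCBr | starting material
2 | (R)-propylene oxide | C[C@@H]1CO1 | starting material
3 | [4-(trimethylsilyl)but-3-yn-1-yl]magnesium bromide | C[Si](C)(C)C#CCC[Mg]Br | intermediate
4 | (R)-7-(trimethylsilyl)hept-6-yn-2-ol | C[C@@H](O)CCCC#C[Si](C)(C)C | intermediate
5 | (R)-hept-6-yn-2-ol | C[C@@H](O)CCCC#C | intermediate
6 | methyl hex-5-ynoate | C#CCCCC(=O)OC | starting material
7 | 4-chlorobut-2-yn-1-ol | OCC#CCCl | starting material
8 | 4-iodobut-2-yn-1-ol | OCC#CCI | intermediate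
9 | copper acetylide of methyl hex-5-ynoate | COC(=O)CCCC#C[Cu] | intermediate
10 | methyl 10-hydroxydeca-5,8-diynoate | OCC#CCC#CCCCC(=O)OC | intermediate
11 | methyl 10-bromodeca-5,8-diynoate | BrCC#CCC#CCCCC(=O)OC | intermediate
12 | prop-2-yn-1-ol | C#CCO | starting material
13 | copper acetylide of prop-2-yn-1-ol | OCC#C[Cu] | intermediate
14 | methyl 13-hydroxytrideca-5,8,11-triynoate | OCC#CCC#CCC#CCCCC(=O)OC | intermediate
15 | methyl 13-bromotrideca-5,8,11-triynoate | BrCC#CCC#CCC#CCCCC(=O)OC | intermediate
16 | copper acetylide of (R)-hept-6-yn-2-ol | C[C@@H](O)CCCC#C[Cu] | intermediate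
17 | methyl (19R)-19-hydroxyicosa-5,8,11,14-tetraynoate | C[C@@H](O)CCCC#CCC#CCC#CCC#CCCCC(=O)OC | intermediate
18 | methyl (5Z,8Z,11Z,14Z,19R)-19-hydroxyicosa-5,8,11,14-tetraenoate | C[C@@H](O)CCC/C=C\C/C=C\C/C=C\C/C=C\CCCC(=O)OC | intermediate
19 | 19(R)-hydroxyarachidonic acid | C[C@@H](O)CCC/C=C\C/C=C\C/C=C\C/C=C\CCCC(=O)O | intermediate
20 | 19(R)-hydroxy-prostaglandin G2 (15-hydroperoxide) | C[C@@H](O)CCC[C@H](OO)/C=C/[C@@H]1[C@@H](C/C=C\CCCC(=O)O)[C@@H]2C[C@H]1OO2 | intermediate
21 | 19(R)-hydroxy-prostaglandin H2 | C[C@@H](O)CCC[C@H](O)/C=C/[C@@H]1[C@@H](C/C=C\CCCC(=O)O)[C@@H]2C[C@H]1OO2 | intermediate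
22 | 19(R)-hydroxy-prostaglandin F2α | C[C@@H](O)CCC[C@H](O)/C=C/[C@@H]1[C@@H](C/C=C\CCCC(=O)O)[C@@H](O)C[C@H]1O | target

**Step count**

Total: 11 steps. Longest linear sequence: 9 steps (steps 3 to 11, from methyl hex-5-ynoate); steps 1 and 2 form the side branch that joins at step 7.

**Steps most likely to fail**

**Step 10.** The hydroxylated ω-tail may bind in a non-productive fold, so that turnover stalls or stops after the first oxygenation. The enzyme may inactivate itself before the substrate is consumed. The endoperoxide may also rearrange in buffer to 9-oxo and 11-oxo isomers before it is extracted.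

Fallback (sets out from 5, returns at 22): the ring is taken from the commercial bicyclic lactone aldehyde (3aR,4R,5R,6aS)-4-formyl-2-oxohexahydro-2H-cyclopenta[b]furan-5-yl benzoate, and the hydroxylated lower chain is attached by Horner–Wadsworth–Emmons olefination.
- 5 is silylated (tBuMe2SiCl, imidazole, DMF) to (R)-tert-butyl(hept-6-yn-2-yloxy)dimethylsilane F1.
- Lithiation (n-BuLi, THF, −78 °C) and quenching with diethyl chlorophosphate should give diethyl [(6R)-6-(tert-butyldimethylsilyloxy)hept-1-yn-1-yl]phosphonate F2.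
- Butan-1-amine adds to the β-carbon to give the enamine diethyl [(6R)-2-(butylamino)-6-(tert-butyldimethylsilyloxy)hept-1-en-1-yl]phosphonate F3, which two-phase aqueous oxalic acid hydrolyses to diethyl [(6R)-6-(tert-butyldimethylsilyloxy)-2-oxoheptyl]phosphonate F4.
- Olefination of the lactone aldehyde with F4 (LiCl, iPr2NEt, MeCN) should give the enone (3aR,4R,5R,6aS)-4-[(1E,7R)-7-(tert-butyldimethylsilyloxy)-3-oxooct-1-en-1-yl]-2-oxohexahydro-2H-cyclopenta[b]furan-5-yl benzoate F5.
- Corey–Bakshi–Shibata reduction with the (R)-configured B-methyl oxazaborolidine and catecholborane (toluene, −78 °C) should set the 15S carbinol in the (1E,3S,7R)-3-hydroxy benzoate F6.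
- Methanolysis (K2CO3, MeOH) removes the benzoate to give (3aR,4R,5R,6aS)-4-[(1E,3S,7R)-7-(tert-butyldimethylsilyloxy)-3-hydroxyoct-1-en-1-yl]-5-hydroxyhexahydro-2H-cyclopenta[b]furan-2-one F7.
- iBu2AlH (CH2Cl2, −78 °C) reduces the lactone to the lactol, the corresponding hexahydro-2H-cyclopenta[b]furan-2,5-diol F8.
- Wittig reaction with excess ylide from (4-carboxybutyl)triphenylphosphonium bromide and KOtBu (THF, 0 °C → rt) should install the 5Z chain and give 19-O-tert-butyldimethylsilyl-19(R)-hydroxy-prostaglandin F2α F9.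
- Aqueous HF in MeCN at 0 °C removes the silyl ether to give 22.

**Step 8.** Reduction of four alkynes in one operation may overshoot at some positions, stop short at others, or isomerise Z to E, giving a mixture of near-identical polarity that is hard to purify.

Fallback (sets out from 10, uses 12 and 5, returns at 18): the reduction is split into two two-fold reductions so that each hydrogenation acts on a skipped diyne only.
- 10 is semi-hydrogenated (H2, P-2 nickel boride Ni2B, ethylenediamine, EtOH) to methyl (5Z,8Z)-10-hydroxydeca-5,8-dienoate F10.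
- The Appel reaction (CBr4, PPh3, CH2Cl2, −20 °C) gives methyl (5Z,8Z)-10-bromodeca-5,8-dienoate F11.
- Copper-mediated SN2 coupling of this primary allylic bromide with 12 (CuI, Cs2CO3, DMF) should give methyl (5Z,8Z)-13-hydroxytrideca-5,8-dien-11-ynoate F12.
- A second Appel reaction gives methyl (5Z,8Z)-13-bromotrideca-5,8-dien-11-ynoate F13.
- Coupling with 5 (CuI, Cs2CO3, DMF) gives methyl (5Z,8Z,19R)-19-hydroxyicosa-5,8-diene-11,14-diynoate F14.
- Semi-hydrogenation of the two remaining alkynes under the same nickel conditions should give 18.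

**Step 7** (with the bromide made in step 6). The skipped triyne propargylic bromide may polymerise or autoxidise before it couples, and the base may cause propargyl-to-allenyl isomerisation in the triyne during the slow final union.

Fallback (sets out from 5 and 11, returns at 17): the C20 chain is joined two-plus-two at C10–C11, so that the electrophile is the more robust diyne bromide 11 and no triyne bromide is handled.
- 5 is coupled with 3-bromo-1-(trimethylsilyl)prop-1-yne (CuI, Cs2CO3, DMF) to give (R)-10-(trimethylsilyl)deca-6,9-diyn-2-ol F15.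
- Buffered desilylation (nBu4NF, AcOH, THF, 0 °C) gives (R)-deca-6,9-diyn-2-ol F16.
- F16 is coupled at once with 11 (CuI, Cs2CO3, DMF, 0 °C → rt) to give 17.

**Further compounds**

F1 | step 10 | (R)-tert-butyl(hept-6-yn-2-yloxy)dimethylsilane | C[C@@H](O[Si](C)(C)C(C)(C)C)CCCC#C
F2 | step 10 | diethyl [(6R)-6-(tert-butyldimethylsilyloxy)hept-1-yn-1-yl]phosphonate | C[C@@H](O[Si](C)(C)C(C)(C)C)CCCC#CP(=O)(OCC)OCC
F3 | step 10 | diethyl [(6R)-2-(butylamino)-6-(tert-butyldimethylsilyloxy)hept-1-en-1-yl]phosphonate | C[C@@H](O[Si](C)(C)C(C)(C)C)CCCC(NCCCC)=CP(=O)(OCC)OCC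
F4 | step 10 | diethyl [(6R)-6-(tert-butyldimethylsilyloxy)-2-oxoheptyl]phosphonate | C[C@@H](O[Si](C)(C)C(C)(C)C)CCCC(=O)CP(=O)(OCC)OCC
F5 | step 10 | (3aR,4R,5R,6aS)-4-[(1E,7R)-7-(tert-butyldimethylsilyloxy)-3-oxooct-1-en-1-yl]-2-oxohexahydro-2H-cyclopenta[b]furan-5-yl benzoate | C[C@@H](O[Si](C)(C)C(C)(C)C)CCCC(=O)/C=C/[C@@H]1[C@@H](CC(=O)O2)[C@@H]2C[C@H]1OC(=O)c3ccccc3
F6 | step 10 | (3aR,4R,5R,6aS)-4-[(1E,3S,7R)-7-(tert-butyldimethylsilyloxy)-3-hydroxyoct-1-en-1-yl]-2-oxohexahydro-2H-cyclopenta[b]furan-5-yl benzoate | C[C@@H](O[Si](C)(C)C(C)(C)C)CCC[C@H](O)/C=C/[C@@H]1[C@@H](CC(=O)O2)[C@@H]2C[C@H]1OC(=O)c3ccccc3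
F7 | step 10 | (3aR,4R,5R,6aS)-4-[(1E,3S,7R)-7-(tert-butyldimethylsilyloxy)-3-hydroxyoct-1-en-1-yl]-5-hydroxyhexahydro-2H-cyclopenta[b]furan-2-one | C[C@@H](O[Si](C)(C)C(C)(C)C)CCC[C@H](O)/C=C/[C@@H]1[C@@H](CC(=O)O2)[C@@H]2C[C@H]1O
F8 | step 10 | (3aR,4R,5R,6aS)-4-[(1E,3S,7R)-7-(tert-butyldimethylsilyloxy)-3-hydroxyoct-1-en-1-yl]hexahydro-2H-cyclopenta[b]furan-2,5-diol (lactol, both anomers) | C[C@@H](O[Si](C)(C)C(C)(C)C)CCC[C@H](O)/C=C/[C@@H]1[C@@H](CC(O)O2)[C@@H]2C[C@H]1O
F9 | step 10 | 19-O-tert-butyldimethylsilyl-19(R)-hydroxy-prostaglandin F2α | C[C@@H](O[Si](C)(C)C(C)(C)C)CCC[C@H](O)/C=C/[C@@H]1[C@@H](C/C=C\CCCC(=O)O)[C@@H](O)C[C@H]1O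
F10 | step 8 | methyl (5Z,8Z)-10-hydroxydeca-5,8-dienoate | OC/C=C\C/C=C\CCCC(=O)OC
F11 | step 8 | methyl (5Z,8Z)-10-bromodeca-5,8-dienoate | BrC/C=C\C/C=C\CCCC(=O)OC
F12 | step 8 | methyl (5Z,8Z)-13-hydroxytrideca-5,8-dien-11-ynoate | OCC#CC/C=C\C/C=C\CCCC(=O)OC
F13 | step 8 | methyl (5Z,8Z)-13-bromotrideca-5,8-dien-11-ynoate | BrCC#CC/C=C\C/C=C\CCCC(=O)OC
F14 | step 8 | methyl (5Z,8Z,19R)-19-hydroxyicosa-5,8-diene-11,14-diynoate | C[C@@H](O)CCCC#CCC#CC/C=C\C/C=C\CCCC(=O)OC
F15 | step 7 | (R)-10-(trimethylsilyl)deca-6,9-diyn-2-ol | C[C@@H](O)CCCC#CCC#C[Si](C)(C)C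
F16 | step 7 | (R)-deca-6,9-diyn-2-ol | C[C@@H](O)CCCC#CCC#C
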